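After 0.500 d the gamma flask, charged at once with substrate and reagent at equal concentrations, reads mono adduct 41.4% and bis adduct 24.0%. A mono adduct has taken one reagent and a bis adduct two, so these readings account for 89.4% of the gamma reagent. I follow one reagent molecule through the south-east flask, where substrate is dosed into the whole reagent charge; at its fork it meets substrate or mono adduct.

| flask | substrate | reagent | remark | time |
|---|---|---|---|---|
| gamma | 0.25 M | 0.25 M | run made earlier |  |
| delta | 0.25 M | 0.12 M | run made earlier |  |
| beta | 0.25 M | 0.50 M | run made earlier |  |
| theta | 0.50 M | 0.25 M | run made earlier |  |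
| north | 0.25 M | 0.250 M (fed, over 12.0 d) | a stirred flask in which reagent is dosed at a steady rate over 12.0 d without added volume, worked up at 15 d | 15 d |
| north-east | 0.25 M | 0.250 M | a closed flask charged with all of it at once and left for 15 d | 15 d |
| south-west | 0.25 M | 0.250 M | a single well-mixed tank run continuously and read at steady state, 15 d in it on average |  |
| south-east | 0.25 M (fed, over 12.0 d) | 0.250 M | a stirred flask in which substrate is dosed at a steady rate over 12.0 d without added volume, worked up at 15 d | 15 d |

| run | time / d | mono adduct / % | bis adduct / % |
|---|---|---|---|
| gamma | 0.500 | 41.4 | 24.0 |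
| gamma | 1.25 | 33.9 | 24.4 |
| gamma | 2.50 | 29.6 | 24.9 |
| gamma | 4.00 | 27.2 | 25.2 |
| gamma | 5.00 | 26.6 | 25.1 |
| gamma | 8.00 | 24.9 | 25.2 |
| gamma | 10.0 | 23.5 | 24.7 |
| delta | 0.833 | 25.9 | 5.6 |
| delta | 2.50 | 18.0 | 5.5 |
| delta | 4.00 | 15.4 | 5.9 |
| delta | 6.00 | 12.7 | 6.0 |
| delta | 10.0 | 10.5 | 6.1 |
| delta | 12.0 | 8.6 | 5.9 |
| delta | 15.0 | 7.0 | 5.4 |
| beta | 1.25 | 6.1 | 87.4 |
| beta | 1.67 | 4.3 | 90.1 |
| beta | 3.00 | 2.7 | 93.3 |
| beta | 4.00 | 2.2 | 94.3 |
| beta | 6.00 | 1.3 | 96.5 |
| beta | 10.0 | 0.7 | 97.5 |
| beta | 15.0 | 0.5 | 97.9 |
| theta | 1.25 | 19.9 | 6.0 |
| theta | 4.00 | 11.4 | 6.5 |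
| theta | 8.00 | 7.2 | 6.0 |
| theta | 10.0 | 6.0 | 6.7 |
| theta | 15.0 | 4.0 | 6.2 |

(readings scatter by 0.3 percentage points)

- a species is counted by the substrate in it: one side product counts as two
- the stated concentrations are those of everything mixed, before any reaction; amounts are the same in each set-up
- the feed brings no volume worth counting
- the earlier runs were made in a closed, stirred flask

- the set-up with the highest share of mono adduct in all that became mono adduct or bis adduct or side product or isomer of the product, at the outlet or at the end ("none" if the first two lie within 2 percentage points) (north / north-east / south-west / south-east / none)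
- share of mono adduct in all that became mono adduct or bis adduct or side product or isomer of the product, at the outlet or at the end, north
- share of mono adduct in all that became mono adduct or bis adduct or side product or isomer of the product, at the outlet or at the end, north-east
- share of mono adduct in all that became mono adduct or bis adduct or side product or isomer of the product, at the outlet or at the end, south-west
- share of mono adduct in all that became mono adduct or bis adduct or side product or isomer of the product, at the outlet or at the end, south-east

Each bis adduct takes two reagents, so in south-east bis adduct can reach 50.0% of the substrate, [reagent] over twice [substrate] as charged: the bis ceiling. At the ceiling every reagent sits in bis adduct, which puts the mono share at zero, my bound from below. For the bound from above I assume that south-east makes at least the bis adduct read in gamma, 25.2% at 4.00 d. That leaves 49.6% of the reagent in singly reacted forms, and counting them as mono adduct gives a share of 66.3%. To tighten it, the gamma spell of 0.500 d is far shorter than the dosing time of 12.0 d, and one such spell feeds 4.17% of the substrate. If that much stands as mono adduct, it costs the ceiling half its amount, and my share is 8.00%.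

The forecast gives south-east 10%, between 3% and 18%, “mostly bis, with substrate left over”. That is inside my bracket and above my reckoning. It gives 6% for north, 22% for north-east and 15% for south-west, and names north-east as best.

South-east gives 6.77%; north gives 20.0%, south-west 20.3%, and north-east is best at 23.5%. At 15.0 d south-east holds bis adduct 45.0% with 0% left of reagent, the limiting reagent. Bis adduct stands 5 percentage points under the ceiling, so 10.0 points of the reagent charge lies outside bis adduct.

    substrate + reagent → mono adduct + released group (k = 7.40 × 10⁻⁴ L mol⁻¹ s⁻¹)
    reagent + mono adduct → bis adduct + released group (k = 3.80 × 10⁻⁴ L mol⁻¹ s⁻¹)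
    substrate + mono adduct → side product (k = 1.30 × 10⁻⁵ L mol⁻¹ s⁻¹)
    mono adduct ⇌ isomer of the product (K = 0.540, k = 4.70 × 10⁻⁶ s⁻¹)

With 0.10 M of reagent, the same dosing has a bis ceiling of 20.0%. That flask ends with bis adduct 15.2%, substrate 69.3% and a mono share of 7.45%.

Readings and results were computed with constants of no real substance; the scatter is artificial.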